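## Analysis of the target

The target is a flavonolignan. Its core is a (2S)-5,7-dihydroxyflavanone: ring A is the phloroglucinol ring, ring C the dihydropyranone (O1, C2, C3, C4), and ring B a 3,5-dimethoxy-4-oxyphenyl group on C2. The oxygen on C4' of ring B is at the same time the ether oxygen on C8'' of an open guaiacylglycerol chain C7''–C8''–C9'', which ends in a 4-hydroxy-3-methoxyphenyl ring (ring D). There are three stereocentres: C2 (S) in ring C, the benzylic carbinol C7'' (R) and the aryloxy-bearing C8'' (S). C7'' and C8'' are adjacent and erythro (anti in the zigzag drawing). Ring B separates this pair from C2, so neither element can steer the other and each must be set on its own. Two groups are sensitive: C2 epimerises when base opens ring C by retro-oxa-Michael reaction, and C7'' is a para-hydroxybenzylic alcohol that can ionise to a quinone methide under acid or strong base. The hard part is absolute and relative control of an acyclic α-aryloxy-β-hydroxy unit whose ether oxygen is flanked by two methoxy groups, followed by a union with rings A and C that uses neither base nor acid. The strategy rests on the C7''–C8'' bond: C7'' can be the formyl carbon of a vanillin unit, C8'' is the α-carbon of an aryloxyacetaldehyde whose carbonyl carbon becomes C9'', and the erythro relation is the anti outcome of an aldol reaction.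

## Retrosynthetic reasoning

Target 16 is traced back to its 5,7-di-O-benzyl ether 15. Only the two O–benzyl bonds on ring A are cut. Hydrogenolysis is neutral, so it endangers neither C2 (base) nor C7'' (acid). Ring A needs the protection earlier, because a free 7-hydroxyl would deactivate the chromone as a conjugate acceptor.

Compound 15 is cut at the C2–C1' bond into boronic acid 10 and chromone 14. C2 has no stereocentre nearby, so a catalyst must set it, and this cut makes that a fragment union between a flat acceptor and an aryl donor that already carries C7'' and C8''. The forward reaction must transfer the aryl group to C2 of 14 with control of the face and without base, so that ring C does not open. Cuts at O1–C2 or C4–C4a would close ring C late, under basic conditions.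

Chromone 14 comes from acetophenone 12 through enaminone 13; one carbon from a formamide acetal becomes C2. Acetophenone 12 comes from 2,4,6-trihydroxyacetophenone 11 by benzylation of the two hydroxyls that are not hydrogen-bonded to the carbonyl.

Boronic acid 10 comes from aryl bromide 9 by exchange of bromine for boron. The bromine is an inert placeholder during the aldol chemistry, and the three hydroxyl groups of 9 are carried free.

Triol 9 comes from carbonate 8 by cleavage of the aryl carbonate, 8 from aldehyde 7 by reduction of C9'', and 7 by cutting C7''–C8'' into aldehyde 4 and aldehyde 6. This is the only C–C bond between the two side-chain stereocentres, and both fragments are achiral. One catalytic operation should therefore create the bond and both centres, with the anti aldol giving erythro directly. The forward reaction must favour the cross-aldol over self-aldol of 4, anti over syn, and one enantiomer. The carbonate on 6 is an activating group for this one step, since it makes the formyl group more electrophilic than an ether would. It is removed directly afterwards: zerovalent palladium ionises benzyl carbonates with decarboxylation, and an aryl carbonate would not reliably survive the hot alcohol and acetate of the borylation.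

Aldehyde 4 comes from acetal 3 by hydrolysis, and 3 from phenol 1 and bromoacetal 2 by O-alkylation. The hindered aryl ether is thus made at the stage of a simple phenol. Aldehyde 6 comes from vanillin 5 by O-acylation.

## Alternatives that were turned down

Alternative 1: Ring C is cut at O1–C8a and C4–C4a, so that ring A arrives as an aryne. In the forward step, the potassium alkoxide of a β-hydroxy ester, which already holds C2 as an (S)-carbinol and the protected side chain, adds through oxygen to 3,5-bis(benzyloxy)benzyne A2, released by fluoride from an ortho-silyl aryl triflate. The aryl anion, flanked by the new ether oxygen and a benzyloxy group, then attacks the ester and closes ring C to give the fully protected flavanone A1.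
- For it: two ring bonds form in one operation. The alkoxy group of A2 directs the oxygen nucleophile to the remote aryne carbon, so the 5,7-pattern is obtained. C2 is not touched, and the sluggish chromone acceptor and all boron chemistry are avoided. On that last point it is stronger than the chosen route.
- Against it: the C2 carbinol needs its own asymmetric step beforehand. A β-alkoxide of an ester can undergo retro-aldol cleavage. A1 is formed in a medium of strong base and fluoride, which can open ring C and attack the silyl ethers. The aryne precursor costs several steps.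
- Comparison: the chosen route sets C2 in a base-free step and is shorter.

Alternative 2: The C2–C1' bond is cut. In the forward step, an arylboronic acid with the complete erythro side chain (ring D phenol as benzyl ether, diol free) adds 1,4 to chromone 14 under a rhodium catalyst with a chiral diene ligand and gives the tri-O-benzyl flavanone A3.
- For it: catalyst control at C2, no base, high convergence. On C2 it is exactly as strong as the chosen route, which uses the same reaction type as step 8.
- Against it as a strategy: it centres the plan on the easier half of the problem and does not say how C7'' and C8'' arise. The valuable boronic acid is the partner that is normally used in excess. The rhodium precursor must carry ligands that the chiral diene can displace.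
- Comparison: the chosen strategy keeps this endgame and adds a direct answer for the side chain.

Alternative 3: The aryl–C7'' bond is cut. In the forward step, [4-(benzyloxy)-3-methoxyphenyl]magnesium bromide A6 adds to (2S)-2-(4-bromo-2,6-dimethoxyphenoxy)-3-[(triisopropylsilyl)oxy]propanal A5 under Felkin–Anh control, with the aryloxy group anti to the incoming nucleophile, to give the erythro alcohol A4.
- For it: every operation is standard, and C8'' is taken from the chiral pool, so it does not depend on a catalyst. On precedent it is stronger than the chosen route.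
- Against it: A5 has an acidic α-hydrogen next to the aryloxy group and can epimerise under the basic Grignard reagent. A magnesium chelate between the carbonyl oxygen and the ether or methoxy oxygens would lead to the threo isomer, so the diastereoselectivity is uncertain. Only one centre is made in the step; the other costs a sequence of protection, etherification of hindered phenol 1 with inversion, and reduction.
- Comparison: the chosen route makes the bond and both centres catalytically from two achiral pieces that are each reached in three steps or fewer. Its price is a less tested key step.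

Key step: step 4

Remarks on the chemistry (assumptions):
- Locants follow flavonolignan usage as defined in the analysis.
- The (S) antipode of the bisphosphine in step 8 is assumed to give 2S, by analogy with the sense of (S)-biaryl bisphosphine–rhodium catalysts in additions to cyclic enones. Both antipodes are available.

Step 1
Reactants: 1 4-bromo-2,6-dimethoxyphenol; 2 bromoacetaldehyde diethyl acetal
Product: 3 5-bromo-2-(2,2-diethoxyethoxy)-1,3-dimethoxybenzene
Conditions: K2CO3 (2 equiv), KI (0.1 equiv), DMF, 110 °C
Reagents that add atoms: none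
Why: Williamson ether synthesis; the hindered phenoxide and the deactivated β-alkoxy bromide need heat and iodide catalysis, and the aryl bromide and the acetal are inert to carbonate.

Step 2
Reactants: 3 5-bromo-2-(2,2-diethoxyethoxy)-1,3-dimethoxybenzene
Product: 4 (4-bromo-2,6-dimethoxyphenoxy)acetaldehyde
Conditions: 2 M aq. HCl, acetone, 55 °C; dried by azeotrope with toluene and used at once
Reagents that add atoms: water, O
Why: Acid-catalysed acetal hydrolysis; aryl ether, methoxy groups and bromide are stable to dilute acid, and the aldehyde is used fresh because it hydrates and oligomerises on standing.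

Step 3
Reactants: 5 vanillin
Product: 6 benzyl (4-formyl-2-methoxyphenyl) carbonate
Conditions: benzyl chloroformate (1.1 equiv), K2CO3 (1.5 equiv), acetone, 0 °C to rt
Reagents that add atoms: benzyl chloroformate, O=C(Cl)OCc1ccccc1
Why: O-acylation of the phenoxide by the chloroformate; the carbonate turns the electron-donating phenol oxygen into a weakly withdrawing group and so raises the electrophilicity of the formyl group.

Step 4
Reactants: 4 (4-bromo-2,6-dimethoxyphenoxy)acetaldehyde; 6 benzyl (4-formyl-2-methoxyphenyl) carbonate
Product: 9 (1R,2S)-2-(4-bromo-2,6-dimethoxyphenoxy)-1-(4-hydroxy-3-methoxyphenyl)propane-1,3-diol, via aldol aldehyde 7 (not isolated), via diol carbonate 8 (not isolated)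
Conditions: D-proline (20 mol%), 6 (3 equiv), DMF, 4 °C, 4 added by syringe pump over 24 h; then MeOH, NaBH4, −20 to 0 °C; then K2CO3 (1 equiv), MeOH, rt; aq. NH4Cl
Reagents that add atoms: none
Why: D-Proline condenses with 4, the only enolisable aldehyde present, to the (E)-enamine, whose carbon C8'' attacks the formyl carbon C7'' of 6 in a chair-like transition state in which the carboxylic acid of the catalyst hydrogen-bonds the acceptor oxygen; hydrolysis of the iminium ion releases 7 and the catalyst. The closest known reaction type is the proline-catalysed direct cross-aldol of α-oxyaldehyde donors with non-enolisable aldehydes, which is anti-selective. No ring closes. C8'' is set by the enamine face that the catalyst leaves open and C7'' by the aldehyde face that the acid presents, with the aryl group pseudo-equatorial; since L-proline gives the (2S,3S) anti series, D-proline should give (2R,3R)-7, which is the erythro 7''R,8''S pattern once C9'' is reduced (the descriptor at C8'' changes only because CH2OH ranks below C7''). The step needs cross- over self-aldol selectivity, anti over syn selectivity and enantioselectivity; the first is served by 6 being non-enolisable, in excess and activated by the carbonate and by the low stationary concentration of 4, the other two by the catalyst. NaBH4 is added before work-up so that the α-aryloxy-β-hydroxy aldehyde can neither epimerise at C8'' nor revert by retro-aldol cleavage. K2CO3 in MeOH then removes the carbonate by transesterification, because it has done its work and would not survive the palladium step.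

Step 5
Reactants: 9 (1R,2S)-2-(4-bromo-2,6-dimethoxyphenoxy)-1-(4-hydroxy-3-methoxyphenyl)propane-1,3-diol
Product: 10 (4-{[(1R,2S)-1,3-dihydroxy-1-(4-hydroxy-3-methoxyphenyl)propan-2-yl]oxy}-3,5-dimethoxyphenyl)boronic acid
Conditions: Pd(OAc)2 (2 mol%), 2-dicyclohexylphosphino-2',4',6'-triisopropylbiphenyl (XPhos, 4 mol%), B2(OH)4 (3 equiv), KOAc (3 equiv), EtOH, 80 °C
Reagents that add atoms: tetrahydroxydiboron, OB(O)B(O)O
Why: Miyaura borylation (oxidative addition of zerovalent palladium into C–Br, acetate-assisted transmetalation from the diboron reagent, reductive elimination); B2(OH)4 gives the free boronic acid that the base-free rhodium step needs. KOAc is too weak to start a Suzuki coupling of the product or to disturb the phenol and the diol.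

Step 6
Reactants: 11 2,4,6-trihydroxyacetophenone
Product: 12 1-[2,4-bis(benzyloxy)-6-hydroxyphenyl]ethanone
Conditions: benzyl bromide (2.05 equiv), K2CO3 (2.2 equiv), DMF, rt to 50 °C
Reagents that add atoms: benzyl bromide, BrCc1ccccc1
Why: Williamson ether synthesis; one ortho hydroxyl stays hydrogen-bonded to the carbonyl and is the least nucleophilic, so two benzyl groups go on and the chelated hydroxyl needed for ring closure remains free.

Step 7
Reactants: 12 1-[2,4-bis(benzyloxy)-6-hydroxyphenyl]ethanone
Product: 14 5,7-bis(benzyloxy)-4H-chromen-4-one, via enaminone 13 (not isolated)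
Conditions: Me2NCH(OMe)2 (3 equiv), toluene, 100 °C; evaporate; then conc. HCl (2 equiv), CH2Cl2, 40 °C
Reagents that add atoms: N,N-dimethylformamide dimethyl acetal, COC(OC)N(C)C
Why: Condensation of the methyl ketone with the formamide acetal gives the enaminone, and acid then promotes addition of the phenol oxygen to the β-carbon and loss of dimethylamine (addition–elimination), the standard chromone synthesis from 2-hydroxyacetophenones.

Step 8
Reactants: 10 (4-{[(1R,2S)-1,3-dihydroxy-1-(4-hydroxy-3-methoxyphenyl)propan-2-yl]oxy}-3,5-dimethoxyphenyl)boronic acid; 14 5,7-bis(benzyloxy)-4H-chromen-4-one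
Product: 15 (2S)-5,7-bis(benzyloxy)-2-(4-{[(1R,2S)-1,3-dihydroxy-1-(4-hydroxy-3-methoxyphenyl)propan-2-yl]oxy}-3,5-dimethoxyphenyl)-2,3-dihydro-4H-chromen-4-one
Conditions: [Rh(OH)(cod)]2 (2.5 mol%), (S)-6,6'-dimethoxy-2,2'-bis[bis(3,4,5-trifluorophenyl)phosphino]-1,1'-biphenyl ((S)-MeO-F12-BIPHEP, 5.5 mol%), 14 (2 equiv), dioxane/H2O 10:1, 40 °C, no added base
Reagents that add atoms: none
Why: Hayashi–Miyaura asymmetric 1,4-addition, a known reaction of chromones with arylboronic acids: the aryl group passes from boron to the hydroxorhodium complex, C2=C3 of 14 inserts into the aryl–rhodium bond and water protonates the oxa-π-allyl species. C2 is set by the chiral bisphosphine alone, because C7'' and C8'' are too remote to match or mismatch. The electron-poor ligand gives the activity a chromone needs, and the absence of base protects the flavanone from ring opening.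

Step 9
Reactants: 15 (2S)-5,7-bis(benzyloxy)-2-(4-{[(1R,2S)-1,3-dihydroxy-1-(4-hydroxy-3-methoxyphenyl)propan-2-yl]oxy}-3,5-dimethoxyphenyl)-2,3-dihydro-4H-chromen-4-one
Product: 16 (2S)-2-(4-{[(1R,2S)-1,3-dihydroxy-1-(4-hydroxy-3-methoxyphenyl)propan-2-yl]oxy}-3,5-dimethoxyphenyl)-5,7-dihydroxy-2,3-dihydro-4H-chromen-4-one
Conditions: H2 (1 atm), 10% Pd/C, EtOAc/MeOH 4:1, rt, stopped as soon as 15 is consumed
Reagents that add atoms: none
Why: Hydrogenolysis of the two aryl benzyl ethers, which cleave much faster than the benzylic C7''–OH bond, the O1–C2 bond or the ketone; the neutral medium leaves all three stereocentres untouched.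

## Compound list

1 | 4-bromo-2,6-dimethoxyphenol | COc1cc(Br)cc(OC)c1O | starting material
2 | bromoacetaldehyde diethyl acetal (2-bromo-1,1-diethoxyethane) | CCOC(CBr)OCC | starting material
3 | 5-bromo-2-(2,2-diethoxyethoxy)-1,3-dimethoxybenzene | CCOC(COc1c(OC)cc(Br)cc1OC)OCC | intermediate
4 | (4-bromo-2,6-dimethoxyphenoxy)acetaldehyde | O=CCOc1c(OC)cc(Br)cc1OC | intermediate
5 | vanillin (4-hydroxy-3-methoxybenzaldehyde) | COc1cc(C=O)ccc1O | starting material
6 | benzyl (4-formyl-2-methoxyphenyl) carbonate | COc1cc(C=O)ccc1OC(=O)OCc1ccccc1 | intermediate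
7 | benzyl {4-[(1R,2R)-2-(4-bromo-2,6-dimethoxyphenoxy)-1-hydroxy-3-oxopropyl]-2-methoxyphenyl} carbonate | COc1cc([C@@H](O)[C@H](C=O)Oc2c(OC)cc(Br)cc2OC)ccc1OC(=O)OCc1ccccc1 | intermediate
8 | benzyl {4-[(1R,2S)-2-(4-bromo-2,6-dimethoxyphenoxy)-1,3-dihydroxypropyl]-2-methoxyphenyl} carbonate | COc1cc([C@@H](O)[C@H](CO)Oc2c(OC)cc(Br)cc2OC)ccc1OC(=O)OCc1ccccc1 | intermediate
9 | (1R,2S)-2-(4-bromo-2,6-dimethoxyphenoxy)-1-(4-hydroxy-3-methoxyphenyl)propane-1,3-diol | COc1cc([C@@H](O)[C@H](CO)Oc2c(OC)cc(Br)cc2OC)ccc1O | intermediate
10 | (4-{[(1R,2S)-1,3-dihydroxy-1-(4-hydroxy-3-methoxyphenyl)propan-2-yl]oxy}-3,5-dimethoxyphenyl)boronic acid | COc1cc([C@@H](O)[C@H](CO)Oc2c(OC)cc(B(O)O)cc2OC)ccc1O | intermediate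
11 | 2,4,6-trihydroxyacetophenone | CC(=O)c1c(O)cc(O)cc1O | starting material
12 | 1-[2,4-bis(benzyloxy)-6-hydroxyphenyl]ethanone | CC(=O)c1c(O)cc(OCc2ccccc2)cc1OCc1ccccc1 | intermediate
13 | (2E)-1-[2,4-bis(benzyloxy)-6-hydroxyphenyl]-3-(dimethylamino)prop-2-en-1-one | CN(C)/C=C/C(=O)c1c(O)cc(OCc2ccccc2)cc1OCc1ccccc1 | intermediate
14 | 5,7-bis(benzyloxy)-4H-chromen-4-one | O=c1ccoc2cc(OCc3ccccc3)cc(OCc3ccccc3)c12 | intermediate
15 | (2S)-5,7-bis(benzyloxy)-2-(4-{[(1R,2S)-1,3-dihydroxy-1-(4-hydroxy-3-methoxyphenyl)propan-2-yl]oxy}-3,5-dimethoxyphenyl)-2,3-dihydro-4H-chromen-4-one | COc1cc([C@@H](O)[C@H](CO)Oc2c(OC)cc([C@@H]3CC(=O)c4c(OCc5ccccc5)cc(OCc5ccccc5)cc4O3)cc2OC)ccc1O | intermediate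
16 | (2S)-2-(4-{[(1R,2S)-1,3-dihydroxy-1-(4-hydroxy-3-methoxyphenyl)propan-2-yl]oxy}-3,5-dimethoxyphenyl)-5,7-dihydroxy-2,3-dihydro-4H-chromen-4-one | COc1cc([C@@H](O)[C@H](CO)Oc2c(OC)cc([C@@H]3CC(=O)c4c(O)cc(O)cc4O3)cc2OC)ccc1O | target

## Step count and least certain steps

Total step count: 9. Longest linear sequence: 6 steps (steps 1, 2, 4, 5, 8, 9).

**Step 4 (key step).**
- Self-aldol of 4 may outrun the cross-aldol, because an α-aryloxy aldehyde is itself a better electrophile than an aryl aldehyde, even an activated one.
- Anti selectivity with aryl acceptors is usually only moderate, so the syn (threo) diol may have to be separated after reduction.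
- The benzyloxycarbonyl group of 6 may transfer to the proline nitrogen and consume the catalyst. A more hindered acyl group on the vanillin oxygen would be the first adjustment.
- Any delay before reduction allows retro-aldol equilibration.
- Fallback, setting out from 1 and 6 and returning at 9: an auxiliary-controlled aldol followed by inversion at C7''. Phenol 1 is alkylated with bromoacetic acid (NaOH, H2O, reflux) to (4-bromo-2,6-dimethoxyphenoxy)acetic acid F1. Its pivaloyl mixed anhydride (t-BuCOCl, Et3N, LiCl, THF) acylates (4R)-4-benzyl-1,3-oxazolidin-2-one to give the N-acyl oxazolidinone F2. The (Z)-boron enolate (Bu2BOTf, i-Pr2NEt, CH2Cl2, −78 °C) adds to 6 in an Evans syn aldol and gives the threo aldol adduct F3, in which C8'' already has its final configuration. LiBH4 (THF/MeOH, 0 °C) removes the auxiliary and the carbonate to give the threo triol F4. The phenol and the primary alcohol are silylated (t-BuMe2SiCl, imidazole, DMF) to the threo bis-silyl ether F5. A Mitsunobu reaction with 4-nitrobenzoic acid (PPh3, diisopropyl azodicarboxylate, toluene) inverts C7'' and gives the erythro 4-nitrobenzoate F6. i-Bu2AlH (CH2Cl2, −78 °C) removes the ester while the phenol is still silylated, so that no quinone methide can form, and gives the erythro bis-silyl ether F7. Bu4NF buffered with AcOH (THF) then gives 9.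

**Step 8.**
- Protodeboronation of the electron-rich boronic acid may be faster than insertion of the doubly alkoxylated, electron-rich chromone. This matters because 10 is the valuable partner and cannot be used in large excess.
- The sense or level of facial selectivity may be lower than hoped.
- Fallback, setting out from 9 and 12 and returning at 15: ring C is closed from a chalcone and C2 is corrected by kinetic resolution. Reductive carbonylation of 9 (CO/H2, Pd(OAc)2, di(1-adamantyl)-n-butylphosphine, TMEDA, toluene, 100 °C) gives the side-chain benzaldehyde F8. Claisen–Schmidt condensation with 12 (KOH, EtOH, rt) gives the 2'-hydroxychalcone F9. NaOAc in refluxing EtOH closes ring C by oxa-Michael addition to the flavanone F10 as both C2 epimers. Asymmetric transfer hydrogenation with RuCl[(R,R)-TsDPEN](p-cymene) in HCO2H/Et3N is expected to reduce only the 2R epimer, to the cis-flavan-4-ol F11. The unreduced ketone 15 is then separated by chromatography.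

**Step 5.**
- Protodebromination or homocoupling may compete on the unprotected triol.
- Etherification at C7'' through a quinone methide is possible in hot ethanol.
- The polar boronic acid may be hard to purify.
- Fallback, setting out from 9 and returning at 10: boron is introduced through an aryllithium instead of palladium. The three hydroxyl groups are capped (Et3SiCl, imidazole, DMF) to the tris(triethylsilyl) ether F12. n-BuLi (THF, −78 °C) exchanges the bromine, B(OiPr)3 traps the aryllithium, and aqueous work-up gives the silylated boronic acid F13. AcOH/THF/H2O at rt removes the silyl groups to give 10.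

**Step 9.**
- Over-reduction is the risk: hydrogenolysis of the para-hydroxybenzylic C7''–OH bond or of the benzylic O1–C2 bond, or reduction of the C4 ketone, if the benzyl ethers cleave more slowly than expected.
- Fallback, setting out from 14 and 10 and returning at 16: ring A is protected with silyl groups so that no hydrogenation is needed. BCl3 (CH2Cl2, −78 to 0 °C) debenzylates 14 to 5,7-dihydroxy-4H-chromen-4-one F14. t-BuMe2SiOTf and 2,6-lutidine (CH2Cl2) give the bis-silyl chromone F15. Addition of 10 under the conditions of step 8 gives the bis-silyl flavanone F16. Et3N·3HF in THF then frees the two phenols under near-neutral conditions and gives 16.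

## Further compounds

F1 | step 4 | (4-bromo-2,6-dimethoxyphenoxy)acetic acid | OC(=O)COc1c(OC)cc(Br)cc1OC
F2 | step 4 | (4R)-4-benzyl-3-[(4-bromo-2,6-dimethoxyphenoxy)acetyl]-1,3-oxazolidin-2-one | O=C(COc1c(OC)cc(Br)cc1OC)N1C(=O)OC[C@H]1Cc1ccccc1
F3 | step 4 | benzyl {4-[(1S,2R)-3-[(4R)-4-benzyl-2-oxo-1,3-oxazolidin-3-yl]-2-(4-bromo-2,6-dimethoxyphenoxy)-1-hydroxy-3-oxopropyl]-2-methoxyphenyl} carbonate | COc1cc([C@H](O)[C@@H](Oc2c(OC)cc(Br)cc2OC)C(=O)N2C(=O)OC[C@H]2Cc2ccccc2)ccc1OC(=O)OCc1ccccc1
F4 | step 4 | (1S,2S)-2-(4-bromo-2,6-dimethoxyphenoxy)-1-(4-hydroxy-3-methoxyphenyl)propane-1,3-diol | COc1cc([C@H](O)[C@H](CO)Oc2c(OC)cc(Br)cc2OC)ccc1O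
F5 | step 4 | (1S,2S)-2-(4-bromo-2,6-dimethoxyphenoxy)-3-{[tert-butyl(dimethyl)silyl]oxy}-1-(4-{[tert-butyl(dimethyl)silyl]oxy}-3-methoxyphenyl)propan-1-ol | COc1cc([C@H](O)[C@H](CO[Si](C)(C)C(C)(C)C)Oc2c(OC)cc(Br)cc2OC)ccc1O[Si](C)(C)C(C)(C)C
F6 | step 4 | (1R,2S)-2-(4-bromo-2,6-dimethoxyphenoxy)-3-{[tert-butyl(dimethyl)silyl]oxy}-1-(4-{[tert-butyl(dimethyl)silyl]oxy}-3-methoxyphenyl)propyl 4-nitrobenzoate | COc1cc([C@@H](OC(=O)c2ccc(cc2)[N+](=O)[O-])[C@H](CO[Si](C)(C)C(C)(C)C)Oc2c(OC)cc(Br)cc2OC)ccc1O[Si](C)(C)C(C)(C)C
F7 | step 4 | (1R,2S)-2-(4-bromo-2,6-dimethoxyphenoxy)-3-{[tert-butyl(dimethyl)silyl]oxy}-1-(4-{[tert-butyl(dimethyl)silyl]oxy}-3-methoxyphenyl)propan-1-ol | COc1cc([C@@H](O)[C@H](CO[Si](C)(C)C(C)(C)C)Oc2c(OC)cc(Br)cc2OC)ccc1O[Si](C)(C)C(C)(C)C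
F8 | step 8 | 4-{[(1R,2S)-1,3-dihydroxy-1-(4-hydroxy-3-methoxyphenyl)propan-2-yl]oxy}-3,5-dimethoxybenzaldehyde | COc1cc([C@@H](O)[C@H](CO)Oc2c(OC)cc(C=O)cc2OC)ccc1O
F9 | step 8 | (2E)-1-[2,4-bis(benzyloxy)-6-hydroxyphenyl]-3-(4-{[(1R,2S)-1,3-dihydroxy-1-(4-hydroxy-3-methoxyphenyl)propan-2-yl]oxy}-3,5-dimethoxyphenyl)prop-2-en-1-one | COc1cc([C@@H](O)[C@H](CO)Oc2c(OC)cc(/C=C/C(=O)c3c(O)cc(OCc4ccccc4)cc3OCc3ccccc3)cc2OC)ccc1O
F10 | step 8 | 5,7-bis(benzyloxy)-2-(4-{[(1R,2S)-1,3-dihydroxy-1-(4-hydroxy-3-methoxyphenyl)propan-2-yl]oxy}-3,5-dimethoxyphenyl)-2,3-dihydro-4H-chromen-4-one, both C2 epimers | COc1cc([C@@H](O)[C@H](CO)Oc2c(OC)cc(C3CC(=O)c4c(OCc5ccccc5)cc(OCc5ccccc5)cc4O3)cc2OC)ccc1O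
F11 | step 8 | (2R,4R)-5,7-bis(benzyloxy)-2-(4-{[(1R,2S)-1,3-dihydroxy-1-(4-hydroxy-3-methoxyphenyl)propan-2-yl]oxy}-3,5-dimethoxyphenyl)-3,4-dihydro-2H-chromen-4-ol | COc1cc([C@@H](O)[C@H](CO)Oc2c(OC)cc([C@H]3C[C@@H](O)c4c(OCc5ccccc5)cc(OCc5ccccc5)cc4O3)cc2OC)ccc1O
F12 | step 5 | tris(triethylsilyl) ether of 9: {4-[(1R,2S)-2-(4-bromo-2,6-dimethoxyphenoxy)-1,3-bis(triethylsilyloxy)propyl]-2-methoxyphenoxy}triethylsilane | COc1cc([C@@H](O[Si](CC)(CC)CC)[C@H](CO[Si](CC)(CC)CC)Oc2c(OC)cc(Br)cc2OC)ccc1O[Si](CC)(CC)CC
F13 | step 5 | [4-({(1R,2S)-1-[3-methoxy-4-(triethylsilyloxy)phenyl]-1,3-bis(triethylsilyloxy)propan-2-yl}oxy)-3,5-dimethoxyphenyl]boronic acid | COc1cc([C@@H](O[Si](CC)(CC)CC)[C@H](CO[Si](CC)(CC)CC)Oc2c(OC)cc(B(O)O)cc2OC)ccc1O[Si](CC)(CC)CC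
F14 | step 9 | 5,7-dihydroxy-4H-chromen-4-one | O=c1ccoc2cc(O)cc(O)c12
F15 | step 9 | 5,7-bis{[tert-butyl(dimethyl)silyl]oxy}-4H-chromen-4-one | O=c1ccoc2cc(O[Si](C)(C)C(C)(C)C)cc(O[Si](C)(C)C(C)(C)C)c12
F16 | step 9 | (2S)-5,7-bis{[tert-butyl(dimethyl)silyl]oxy}-2-(4-{[(1R,2S)-1,3-dihydroxy-1-(4-hydroxy-3-methoxyphenyl)propan-2-yl]oxy}-3,5-dimethoxyphenyl)-2,3-dihydro-4H-chromen-4-one | COc1cc([C@@H](O)[C@H](CO)Oc2c(OC)cc([C@@H]3CC(=O)c4c(O[Si](C)(C)C(C)(C)C)cc(O[Si](C)(C)C(C)(C)C)cc4O3)cc2OC)ccc1O
A1 | alternative 1 | (2S)-5,7-bis(benzyloxy)-2-[4-({(1R,2S)-1-[4-(benzyloxy)-3-methoxyphenyl]-1,3-bis{[tert-butyl(dimethyl)silyl]oxy}propan-2-yl}oxy)-3,5-dimethoxyphenyl]-2,3-dihydro-4H-chromen-4-one | COc1cc([C@@H](O[Si](C)(C)C(C)(C)C)[C@H](CO[Si](C)(C)C(C)(C)C)Oc2c(OC)cc([C@@H]3CC(=O)c4c(OCc5ccccc5)cc(OCc5ccccc5)cc4O3)cc2OC)ccc1OCc1ccccc1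
A2 | alternative 1 | 3,5-bis(benzyloxy)benzyne | C1#CC(OCc2ccccc2)=CC(OCc2ccccc2)=C1
A3 | alternative 2 | (2S)-5,7-bis(benzyloxy)-2-[4-({(1R,2S)-1-[4-(benzyloxy)-3-methoxyphenyl]-1,3-dihydroxypropan-2-yl}oxy)-3,5-dimethoxyphenyl]-2,3-dihydro-4H-chromen-4-one | COc1cc([C@@H](O)[C@H](CO)Oc2c(OC)cc([C@@H]3CC(=O)c4c(OCc5ccccc5)cc(OCc5ccccc5)cc4O3)cc2OC)ccc1OCc1ccccc1
A4 | alternative 3 | (1R,2S)-1-[4-(benzyloxy)-3-methoxyphenyl]-2-(4-bromo-2,6-dimethoxyphenoxy)-3-[(triisopropylsilyl)oxy]propan-1-ol | COc1cc([C@@H](O)[C@H](CO[Si](C(C)C)(C(C)C)C(C)C)Oc2c(OC)cc(Br)cc2OC)ccc1OCc1ccccc1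
A5 | alternative 3 | (2S)-2-(4-bromo-2,6-dimethoxyphenoxy)-3-[(triisopropylsilyl)oxy]propanal | O=C[C@H](CO[Si](C(C)C)(C(C)C)C(C)C)Oc1c(OC)cc(Br)cc1OC
A6 | alternative 3 | [4-(benzyloxy)-3-methoxyphenyl]magnesium bromide | COc1cc([Mg]Br)ccc1OCc1ccccc1
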